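**Retrosynthetic overview**
1. The target is two 7,8-dimethoxy-1-methyl-2-quinolones (quinolone 1, quinolone 2) joined by two cis-fused pyran rings: ring C on quinolone 1 (ring O, O–CH, CH, CH–alkenyl) and ring D on quinolone 2 (ring O, CMe2 and the same CH and O–CH).
2. Last disconnections: ring C is opened at its O–CH bond (acid hydroalkoxylation, step 8), and the alkenyl group is taken off the CH–alkenyl carbon (catalytic asymmetric conjugate alkenylation of a bis-pyran through its ring-opened ortho-quinone methide, step 7).
3. Key disconnection of the bis-pyran (step 6): the aryl ether bond from the ring-D oxygen to C4 of quinolone 2 and the C–C bond between the two ring-fusion carbons, followed in the same flask by the O–CH bond of ring C. The partners are a 3-(hydroxyalkenyl)-4-hydroxyquinolone and a 4-chloro-3-formylquinolone, both made from one 4-hydroxyquinolone.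
4. Enabling feature: in quinolone 2 the ring-D oxygen sits on C4 and the O–CH carbon on C3, a β-oxy-enal pattern that becomes a β-chlorovinyl aldehyde (1,3-bis-electrophile). In the partner, the carbinol oxygen and the alkene carbon next to CMe2 (made nucleophilic by conjugation with the C4 enol oxygen of quinolone 1 through C3 and the CH= carbon) are the matching 1,3-O,C-dinucleophile.
5. Ring order: the two quinolones (step 2), ring D then ring C (step 6), ring C opened (step 7) and re-closed with the three stereocentres in place (step 8).

Key step: step 6

Remark (assumption): the facial sense of the binaphthol catalyst in step 7 is assumed from the usual chair-like boron-ate transition state; if a trial shows the opposite preference, the (S)-catalyst is used instead.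

**Step 1**
Reactants: 1 2,3-dimethoxyaniline
Product: 2 2,3-dimethoxy-N-methylaniline
Conditions: (CH2O)n, NaOMe, MeOH, reflux; then NaBH4, reflux
Reagents that add atoms: paraformaldehyde (formaldehyde), C=O
Why: Selective mono-N-methylation by reductive amination, in which the methoxide-stabilised N-(methoxymethyl)/imine species is reduced by NaBH4 so that over-methylation should be avoided; no stereocentre.

**Step 2**
Reactants: 2 2,3-dimethoxy-N-methylaniline; 3 bis(2,4,6-trichlorophenyl) malonate
Product: 4 4-hydroxy-7,8-dimethoxy-1-methylquinolin-2(1H)-one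
Conditions: Ph2O, 220 °C
Reagents that add atoms: none
Why: Thermal cyclocondensation of an N-alkylaniline with an activated aryl malonate (N-acylation, then intramolecular Friedel–Crafts-type C-acylation at the only free ortho position, which is para to a methoxy group) should give the 4-hydroxy-2-quinolone with the methoxy groups at C7 and C8; no stereocentre.

**Step 3**
Reactants: 4 4-hydroxy-7,8-dimethoxy-1-methylquinolin-2(1H)-one
Product: 5 4-chloro-7,8-dimethoxy-1-methyl-2-oxo-1,2-dihydroquinoline-3-carbaldehyde
Conditions: POCl3, DMF, 0 → 60 °C; then ice-water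
Reagents that add atoms: N,N-dimethylformamide, CN(C)C=O; phosphoryl chloride, O=P(Cl)(Cl)Cl
Why: Vilsmeier–Haack reaction, in which the chloroiminium ion formylates the enolic C3 (far more nucleophilic than the dimethoxybenzo ring) and turns the 4-hydroxyl into chloride, the usual outcome for 4-hydroxy-2-quinolones; no stereocentre.

**Step 4**
Reactants: 4 4-hydroxy-7,8-dimethoxy-1-methylquinolin-2(1H)-one
Product: 6 4-hydroxy-3-iodo-7,8-dimethoxy-1-methylquinolin-2(1H)-one
Conditions: N-iodosuccinimide (1.0 equiv), MeCN, 0 → 25 °C
Reagents that add atoms: N-iodosuccinimide, O=C1CCC(=O)N1I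
Why: Electrophilic iodination of the enolic C3 of the vinylogous acid, which should outpace attack on the benzo ring when one equivalent of reagent is used; no stereocentre.

**Step 5**
Reactants: 6 4-hydroxy-3-iodo-7,8-dimethoxy-1-methylquinolin-2(1H)-one; 7 2-methylbut-3-en-2-ol
Product: 8 4-hydroxy-3-[(E)-3-hydroxy-3-methylbut-1-en-1-yl]-7,8-dimethoxy-1-methylquinolin-2(1H)-one
Conditions: Pd(OAc)2 (5 mol %), n-Bu4NCl, NaHCO3, DMF, 70 °C; work-up at pH 7
Reagents that add atoms: none
Why: Heck reaction, in which carbopalladation of the terminal alkene and β-hydride elimination (the carbinol carbon has no hydrogen) should give only the E allylic alcohol, while the mildly basic medium keeps the product as its enolate so that the tertiary allylic alcohol does not cyclodehydrate; no stereocentre.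

**Step 6**
Reactants: 8 4-hydroxy-3-[(E)-3-hydroxy-3-methylbut-1-en-1-yl]-7,8-dimethoxy-1-methylquinolin-2(1H)-one; 5 4-chloro-7,8-dimethoxy-1-methyl-2-oxo-1,2-dihydroquinoline-3-carbaldehyde
Product: 12 racemic bis-pyran (2H-pyran ring C on quinolone 1 fused to 2,2-dimethyldihydropyran ring D on quinolone 2), via formyl aryl ether 9 (not isolated), via quinone methide aldol adduct 10 (not isolated), via allylic carbinol 11 (not isolated)
Conditions: NaH (2.2 equiv), THF–DMF, 0 °C; then 5, 0 → 45 °C; then AcOH, 25 °C
Reagents that add atoms: none
Why: Proposed new method: the tertiary alkoxide of the dianion of 8 displaces chloride from C4 of 5 by addition–elimination (SNAr on a vinylogous acyl chloride) to give ether 9, whose 4-oxido-3-alkenylquinolone then acts as a vinylogous enolate, the alkene carbon next to CMe2 adding to the neighbouring formyl group (oxide-driven aldol, formally a carbonyl-ene closure) to give ortho-quinone methide 10, and a proton shift restores the hydroxyquinolone as carbinol 11. On acidification the doubly activated carbinol should ionise and the 4-OH of quinolone 1 capture the cation (equivalently, oxa-6π closure of the 1-oxatriene) to give 12. The closest known reaction types are domino SNAr/condensation annulations of 4-chloro-3-formyl-2-quinolones and -coumarins with 1,3-binucleophiles, ortho-hydroxyalkylation of metal phenoxides by aldehydes, and the condensation of 2-vinylphenols with aldehydes to 2H-chromenes. Ring D closes by a 6-(enolexo)-exo-trig aldol after the intermolecular SNAr, and ring C by 6-endo capture of the allylic cation (or disrotatory oxa-6π closure). The only stereocentre of 12, the O–CH carbon, forms racemic and needs no control because step 7 passes through the achiral ring-opened form. The selectivities needed are alkoxide over 4-oxide in the SNAr (the tertiary alkoxide is by far the stronger nucleophile, and any diaryl ether is itself an exchangeable vinylogous anhydride) and γ- over α-attack in the aldol (C3 of quinolone 1 is substituted, and the three-atom tether lets only the γ-carbon reach the aldehyde through a six-membered transition state).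

**Step 7**
Reactants: 12 racemic bis-pyran; 13 (2-methylprop-1-en-1-yl)boronic acid
Product: 14 4-hydroxy-7,8-dimethoxy-1-methyl-3-[(1S)-1-(7,8-dimethoxy-2,2,6-trimethyl-5-oxo-5,6-dihydro-2H-pyrano[3,2-c]quinolin-3-yl)-3-methylbut-2-en-1-yl]quinolin-2(1H)-one
Conditions: (R)-3,3′-bis(pentafluorophenyl)-1,1′-bi-2-naphthol (20 mol %), Mg(Ot-Bu)2 (10 mol %), 4 Å MS, toluene, 70 °C; then H2O
Reagents that add atoms: none
Why: Chiral-diol-catalysed conjugate addition of an alkenylboronic acid (boron-ate 1,4-addition) to the ortho-quinone methide that 12 reaches by thermal retro-oxa-6π opening of ring C, in which the binaphthol-bound boronate coordinates the carbonyl of the fixed s-cis enone and delivers the alkenyl group to one face of the exocyclic carbon, so the (S) centre is set under catalyst control while the racemic O–CH centre of 12 is erased in the achiral open form.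

**Step 8**
Reactants: 14 (S)-alkenylated hydroxyquinolone–pyranoquinolone
Product: 15 target: cis-fused pyrano-pyran bis(7,8-dimethoxy-1-methyl-2-quinolone) with (S)-CH(2-methylprop-1-enyl) and (S)-CH and (R)-O–CH ring-fusion centres
Conditions: PPTS (20 mol %), CH2Cl2, 25 °C
Reagents that add atoms: none
Why: Acid-catalysed intramolecular hydroalkoxylation, in which the dienol-ether-type pyran alkene is protonated at the carbon next to CMe2 much faster than the isobutenyl group, the oxygen-stabilised (vinylogous oxocarbenium) cation is captured by the 4-OH of quinolone 1 in a six-membered cis-fused closure, and, both events being reversible, the existing (S) centre should steer the mixture to the isomer with the alkenyl group trans to the CMe2 arm on the convex face, that is (S) at the new CH and (R) at the new O–CH.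

**Compound list**
1 | 2,3-dimethoxyaniline | COc1cccc(N)c1OC | starting material
2 | 2,3-dimethoxy-N-methylaniline | CNc1cccc(OC)c1OC | intermediate
3 | bis(2,4,6-trichlorophenyl) malonate | O=C(CC(=O)Oc1c(Cl)cc(Cl)cc1Cl)Oc1c(Cl)cc(Cl)cc1Cl | starting material
4 | 4-hydroxy-7,8-dimethoxy-1-methylquinolin-2(1H)-one | COc1ccc2c(O)cc(=O)n(C)c2c1OC | intermediate
5 | 4-chloro-7,8-dimethoxy-1-methyl-2-oxo-1,2-dihydroquinoline-3-carbaldehyde | COc1ccc2c(Cl)c(C=O)c(=O)n(C)c2c1OC | intermediate
6 | 4-hydroxy-3-iodo-7,8-dimethoxy-1-methylquinolin-2(1H)-one | COc1ccc2c(O)c(I)c(=O)n(C)c2c1OC | intermediate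
7 | 2-methylbut-3-en-2-ol | C=CC(C)(C)O | starting material
8 | 4-hydroxy-3-[(E)-3-hydroxy-3-methylbut-1-en-1-yl]-7,8-dimethoxy-1-methylquinolin-2(1H)-one | COc1ccc2c(O)c(/C=C/C(C)(C)O)c(=O)n(C)c2c1OC | intermediate
9 | formyl aryl ether: the tertiary oxygen of 8 bonded to C4 of the 3-formylquinolone, E alkene kept (not isolated) | COc1ccc2c(O)c(/C=C/C(C)(C)Oc3c(C=O)c(=O)n(C)c4c(OC)c(OC)ccc34)c(=O)n(C)c2c1OC | intermediate
10 | quinone methide aldol adduct: ring D closed, secondary carbinol, 3-alkylidenequinoline-2,4-dione of quinolone 1, mixture of stereoisomers (not isolated) | COc1ccc2C(=O)C(=CC3C(O)c4c(OC3(C)C)c5ccc(OC)c(OC)c5n(C)c4=O)C(=O)N(C)c2c1OC | intermediate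
11 | allylic carbinol: 4-hydroxyquinolone 1 bonded through CH= to ring D, racemic, alkene geometry not fixed (not isolated) | COc1ccc2c(O)c(C=C3C(O)c4c(OC3(C)C)c5ccc(OC)c(OC)c5n(C)c4=O)c(=O)n(C)c2c1OC | intermediate
12 | racemic bis-pyran: 2H-pyran ring C on quinolone 1 whose O–CH carbon is bonded to C3 of quinolone 2 and whose alkene carbon carries the CMe2–O arm of ring D | COc1ccc2c3c(c(=O)n(C)c2c1OC)C=C4C(O3)c5c(OC4(C)C)c6ccc(OC)c(OC)c6n(C)c5=O | intermediate
13 | (2-methylprop-1-en-1-yl)boronic acid | CC(C)=CB(O)O | starting material
14 | 4-hydroxy-7,8-dimethoxy-1-methyl-3-[(1S)-1-(7,8-dimethoxy-2,2,6-trimethyl-5-oxo-5,6-dihydro-2H-pyrano[3,2-c]quinolin-3-yl)-3-methylbut-2-en-1-yl]quinolin-2(1H)-one | COc1ccc2c(O)c(c(=O)n(C)c2c1OC)[C@@H](C=C(C)C)C1=Cc2c(c3ccc(OC)c(OC)c3n(C)c2=O)OC1(C)C | intermediate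
15 | target: cis-fused pyrano-pyran bis(7,8-dimethoxy-1-methyl-2-quinolone); CH(2-methylprop-1-enyl) S, adjacent ring-fusion CH S, ring-fusion O–CH R | COc1ccc2c3c(c(=O)n(C)c2c1OC)[C@@H](C=C(C)C)[C@H]1[C@@H](O3)c2c(c3ccc(OC)c(OC)c3n(C)c2=O)OC1(C)C | target

**Step count and risks**
Total steps: 8. Longest linear sequence: 7 (steps 1, 2, 4, 5, 6, 7, 8).

Steps most likely to fail:

Step 6 (Proposed new method). The stabilised 4-oxide of 8 may compete with the tertiary alkoxide for the chloro aldehyde, or the oxide-driven γ-aldol may stall at the ether stage or revert. The fallback uses known chemistry, sets out from 5 and 4 and comes back at 12. Compound 5 is hydrolysed (aq. NaOH, THF, then acid) to 4-hydroxy-7,8-dimethoxy-1-methyl-2-oxo-1,2-dihydroquinoline-3-carbaldehyde F1. Oxa-Michael addition/aldol condensation of F1 with 3-methylbut-2-enal (K2CO3, dioxane, reflux), the established route from salicylaldehydes to 2,2-dimethyl-2H-chromene-3-carbaldehydes, should give 7,8-dimethoxy-2,2,6-trimethyl-5-oxo-5,6-dihydro-2H-pyrano[3,2-c]quinoline-3-carbaldehyde F2. Knoevenagel condensation/oxa-6π electrocyclisation of F2 with 4 (ethylenediammonium diacetate, toluene, 80 °C), the standard formal [3+3] annulation of 4-hydroxy-2-quinolones with enals, should then give 12.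

Step 7. Thermal opening of ring C may be too slow compared with protodeboronation of 13, or facial selectivity may be poor because either carbonyl of the open form can bind boron. The fallback sets out from 12 and comes back at 14. Ring C of 12 is an allylic aryl ether, so copper-catalysed SN2′ substitution with (2-methylprop-1-enyl)magnesium bromide (CuBr·SMe2 cat., THF, −40 °C) should deliver the alkenyl group to the same carbon without prior ring opening. This gives racemic 14, that is 14 together with its enantiomer F3, and preparative chiral SFC should then provide 14.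

Step 8. The isobutenyl group may be protonated and close onto the 4-OH to a dimethylchroman, or the facial selectivity of protonation may be poor if the equilibrium does not favour the desired epimer at the new CH. The fallback sets out from 12 and comes back at 15 by reversing the order of events. HBF4·OEt2 (CH2Cl2, −40 °C) protonates the ring-C alkene of 12 at the carbon next to CMe2 inside the intact cis-fused bicycle, before any isobutenyl group is present. Potassium (2-methylprop-1-enyl)trifluoroborate then captures the oxygen-stabilised cation from the convex face, anti to the CMe2 arm. This should give racemic 15, that is 15 together with its enantiomer F4, separated by preparative chiral SFC.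

**Further compounds**
F1 | step 6 | 4-hydroxy-7,8-dimethoxy-1-methyl-2-oxo-1,2-dihydroquinoline-3-carbaldehyde | COc1ccc2c(O)c(C=O)c(=O)n(C)c2c1OC
F2 | step 6 | 7,8-dimethoxy-2,2,6-trimethyl-5-oxo-5,6-dihydro-2H-pyrano[3,2-c]quinoline-3-carbaldehyde | COc1ccc2c3c(c(=O)n(C)c2c1OC)C=C(C=O)C(C)(C)O3
F3 | step 7 | enantiomer of 14 (second half of racemic 14) | COc1ccc2c(O)c(c(=O)n(C)c2c1OC)[C@H](C=C(C)C)C1=Cc2c(c3ccc(OC)c(OC)c3n(C)c2=O)OC1(C)C
F4 | step 8 | enantiomer of 15 (second half of racemic 15) | COc1ccc2c3c(c(=O)n(C)c2c1OC)[C@H](C=C(C)C)[C@@H]1[C@H](O3)c2c(c3ccc(OC)c(OC)c3n(C)c2=O)OC1(C)C
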